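**Strategy**

The flavonol is cut at C4. This carbonyl carbon lies between C4a of the symmetric 1,3,5-trioxygenated ring A and the oxygen-bearing C3 of ring C, and that placement is what the key step exploits: carbon monoxide supplies C4. A single palladium-catalysed carbonylative α-arylation unites 2-iodo-1,3,5-tris(methoxymethoxy)benzene, CO and the enolate of the ring B ketone 2-(methoxymethoxy)-1-[8-(methoxymethoxy)-2,2-dimethyl-2H-chromen-6-yl]ethanone, forming C4–C4a and C3–C4 and giving the whole carbon framework except the C8 side chain as an open 2-alkoxy-1,3-diketone. Acid then removes the MOM ethers and closes ring C; 7-O-prenylation and an aromatic Claisen shift install the 1,1-dimethylallyl group at C8.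

Key step: step 10

**Remarks on the chemistry**

- The commercial bromophenol 5 carries a methyl ether where the ring B phenol of the target sits. A methyl ether could not be cleaved at the end beside the chromene and the tert-prenyl group, so it is exchanged for a MOM ether at the bromochromene stage (steps 5 and 6).
- In step 10 the ketone 16 is the limiting partner and the cheap iodide 4 is used in excess (about 1.5 equiv). Two equivalents of base are used because the product diketone is more acidic than 16.

**Route**

Step 1
Reactants: 1 phloroglucinol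
Product: 2 1,3,5-tris(methoxymethoxy)benzene
Conditions: NaH (3.3 equiv), MOMCl (3.3 equiv), DMF, 0 °C → rt
Reagents that add atoms: chloromethyl methyl ether (MOMCl), COCCl
Why: Threefold Williamson etherification of the sodium phenoxides with the hard chloromethyl ether in DMF should favour O- over C-alkylation and give the symmetric tris-acetal.

Step 2
Reactants: 2 1,3,5-tris(methoxymethoxy)benzene
Product: 4 2-iodo-1,3,5-tris(methoxymethoxy)benzene, via aryllithium 3 (not isolated)
Conditions: n-BuLi, THF, 0 °C; then I2, −78 °C → rt
Reagents that add atoms: iodine, II; n-butyllithium, [Li]CCCC (supplies only the lithium of intermediate 3)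
Why: Directed ortho-metalation between two chelating MOM-oxy groups followed by iodinolysis of the C–Li bond; the three ring positions are equivalent, so only one iodide can form.

Step 3
Reactants: 5 4-bromo-2-methoxyphenol; 6 3-chloro-3-methylbut-1-yne
Product: 7 4-bromo-2-methoxy-1-[(2-methylbut-3-yn-2-yl)oxy]benzene
Conditions: K2CO3, KI, CuI (cat.), acetone, reflux
Reagents that add atoms: none
Why: Copper-assisted O-propargylation of the potassium phenoxide by the readily ionised tertiary propargylic chloride (Williamson-type etherification), the standard entry to 2,2-dimethylchromenes.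

Step 4
Reactants: 7 4-bromo-2-methoxy-1-[(2-methylbut-3-yn-2-yl)oxy]benzene
Product: 9 6-bromo-8-methoxy-2,2-dimethyl-2H-chromene, via allenylphenol 8 (not isolated)
Conditions: PhNEt2, 190 °C
Reagents that add atoms: none
Why: Aryl propargyl ether Claisen rearrangement to the only free ortho carbon gives the allenylphenol, which closes by 1,5-hydrogen shift and 6π oxa-electrocyclisation to the chromene with bromine para to the ring oxygen.

Step 5
Reactants: 9 6-bromo-8-methoxy-2,2-dimethyl-2H-chromene
Product: 10 6-bromo-2,2-dimethyl-2H-chromen-8-ol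
Conditions: NaSEt, DMF, 120 °C; then 1 M HCl, 0 °C
Reagents that add atoms: none
Why: SN2 demethylation by thiolate at the unhindered methyl carbon; the tertiary chromene ether carbon cannot be attacked in this way, and the unactivated aryl bromide and the styrenic alkene are inert to thiolate.

Step 6
Reactants: 10 6-bromo-2,2-dimethyl-2H-chromen-8-ol
Product: 11 6-bromo-8-(methoxymethoxy)-2,2-dimethyl-2H-chromene
Conditions: NaH, MOMCl, THF, 0 °C → rt
Reagents that add atoms: chloromethyl methyl ether (MOMCl), COCCl
Why: Williamson etherification of the single phenoxide gives an acetal that tolerates the organolithium, enolate and palladium steps and falls off in the final acid step together with the others.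

Step 7
Reactants: 12 methyl glycolate
Product: 13 methyl 2-(methoxymethoxy)acetate
Conditions: MOMCl, i-Pr2NEt, CH2Cl2, 0 °C → rt
Reagents that add atoms: chloromethyl methyl ether (MOMCl), COCCl
Why: Amine-buffered acetalisation of the primary alcohol under non-nucleophilic conditions leaves the methyl ester untouched.

Step 8
Reactants: 13 methyl 2-(methoxymethoxy)acetate
Product: 14 N-methoxy-2-(methoxymethoxy)-N-methylacetamide
Conditions: MeNHOMe·HCl, i-PrMgCl, THF, −20 °C
Reagents that add atoms: N,O-dimethylhydroxylamine hydrochloride, CNOC.Cl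
Why: The chloromagnesium amide formed in the flask attacks the ester and the resulting Weinreb amide resists further addition (direct ester-to-Weinreb-amide aminolysis).

Step 9
Reactants: 11 6-bromo-8-(methoxymethoxy)-2,2-dimethyl-2H-chromene; 14 N-methoxy-2-(methoxymethoxy)-N-methylacetamide
Product: 16 2-(methoxymethoxy)-1-[8-(methoxymethoxy)-2,2-dimethyl-2H-chromen-6-yl]ethan-1-one, via aryllithium 15 (not isolated)
Conditions: n-BuLi, THF, −78 °C; then 14, −78 → 0 °C; H2O quench
Reagents that add atoms: n-butyllithium, [Li]CCCC (supplies only the lithium of intermediate 15)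
Why: Bromine–lithium exchange is much faster at −78 °C than ortho-metalation or addition to the alkene, and the chelated tetrahedral adduct of the Weinreb ketone synthesis prevents double addition.

Step 10
Reactants: 4 2-iodo-1,3,5-tris(methoxymethoxy)benzene; 16 2-(methoxymethoxy)-1-[8-(methoxymethoxy)-2,2-dimethyl-2H-chromen-6-yl]ethan-1-one; 17 carbon monoxide
Product: 18 2-(methoxymethoxy)-1-[8-(methoxymethoxy)-2,2-dimethyl-2H-chromen-6-yl]-3-[2,4,6-tris(methoxymethoxy)phenyl]propane-1,3-dione, drawn as its hydrogen-bonded (E)-enol
Conditions: CO (1 atm), Pd(dba)2 (5 mol%), Xantphos (6 mol%), NaN(SiMe3)2 (2.2 equiv), THF, 60 °C; then AcOH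
Reagents that add atoms: none
Why: Zerovalent palladium inserts into the C–I bond of 4, CO migrates into the aryl–palladium bond to give an aroyl complex of divalent palladium, and the sodium enolate of 16 replaces iodide on the metal and is released by C–C reductive elimination, so that C4–C4a and C3–C4 are formed in one catalytic cycle; the second equivalent of base converts the more acidic diketone into its chelated enolate and pulls the sequence forward. The closest known reaction type is the palladium-catalysed carbonylative α-arylation of aryl ketones with aryl iodides to 1,3-diketones, applied here to an α-alkoxy ketone and a di-ortho-oxygenated iodide. No ring is closed and no stereocentre is created, and the product should be isolated as the enol. The step needs carbonylative C-acylation to win over direct α-arylation and O-acylation: the two ortho MOM-oxy groups slow enolate transfer to the crowded aryl palladium so that CO inserts first, the wide-bite-angle bisphosphine favours the aroyl complex at atmospheric CO pressure, and C-acylation leads to the stabilised β-diketonate. Because 4 is symmetric there is no regiochemical question at ring A, and either ortho oxygen can later close ring C.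

Step 11
Reactants: 18 the pentakis-MOM diketone
Product: 20 3,5,7-trihydroxy-2-(8-hydroxy-2,2-dimethyl-2H-chromen-6-yl)-4H-chromen-4-one, via pentahydroxy diketone 19 (not isolated)
Conditions: 3 M HCl, MeOH–THF, 55 °C
Reagents that add atoms: none
Why: Acid methanolysis removes all five acetals (formaldehyde is trapped as dimethoxymethane, protecting the electron-rich ring A), and a freed ortho phenol then adds 6-exo-trig to the ring B ketone and loses water to the aromatic pyranone, the classical cyclodehydration of 2-oxygenated 1-(2-hydroxyaryl)-1,3-diketones to flavonols.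

Step 12
Reactants: 20 3,5,7-trihydroxy-2-(8-hydroxy-2,2-dimethyl-2H-chromen-6-yl)-4H-chromen-4-one; 21 1-bromo-3-methylbut-2-ene
Product: 22 3,5-dihydroxy-2-(8-hydroxy-2,2-dimethyl-2H-chromen-6-yl)-7-[(3-methylbut-2-en-1-yl)oxy]-4H-chromen-4-one
Conditions: K2CO3 (1.1 equiv), 21 (1.05 equiv), DMF, 0 °C → rt
Reagents that add atoms: none
Why: The 7-OH, a vinylogous acid para to the C4 carbonyl, is clearly the most acidic hydroxyl, whereas 5-OH and 3-OH are tied up in hydrogen bonds to C4=O and the ring B phenol is an ordinary phenol, so one equivalent of weak base should give the 7-phenoxide and Williamson alkylation there.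

Step 13
Reactants: 22 the 7-O-prenyl flavonol
Product: 24 broussonol A, 3,5,7-trihydroxy-2-(8-hydroxy-2,2-dimethyl-2H-chromen-6-yl)-8-(2-methylbut-3-en-2-yl)-4H-chromen-4-one, via dienone 23 (not isolated)
Conditions: PhNEt2, 195 °C, argon
Reagents that add atoms: none
Why: Aromatic Claisen [3,3] rearrangement delivers the allyl unit with inversion to the ortho carbon C8, the intrinsically preferred site of 7-allyloxychromones, and tautomerisation of the dienone restores the 7-OH; the basic solvent suppresses acid-catalysed cyclisation of that phenol onto the new alkene.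

**Compound list**

1 | phloroglucinol | Oc1cc(O)cc(O)c1 | starting material
2 | 1,3,5-tris(methoxymethoxy)benzene | COCOc1cc(OCOC)cc(OCOC)c1 | intermediate
3 | [2,4,6-tris(methoxymethoxy)phenyl]lithium (formed in the flask, not isolated) | [Li]c1c(OCOC)cc(OCOC)cc1OCOC | intermediate
4 | 2-iodo-1,3,5-tris(methoxymethoxy)benzene | COCOc1cc(OCOC)c(I)c(OCOC)c1 | intermediate
5 | 4-bromo-2-methoxyphenol | COc1cc(Br)ccc1O | starting material
6 | 3-chloro-3-methylbut-1-yne | C#CC(C)(C)Cl | starting material
7 | 4-bromo-2-methoxy-1-[(2-methylbut-3-yn-2-yl)oxy]benzene | COc1cc(Br)ccc1OC(C)(C)C#C | intermediate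
8 | 4-bromo-2-methoxy-6-(3-methylbuta-1,2-dien-1-yl)phenol (formed in the flask, not isolated) | COc1cc(Br)cc(C=C=C(C)C)c1O | intermediate
9 | 6-bromo-8-methoxy-2,2-dimethyl-2H-chromene | COc1cc(Br)cc2C=CC(C)(C)Oc12 | intermediate
10 | 6-bromo-2,2-dimethyl-2H-chromen-8-ol | Oc1cc(Br)cc2C=CC(C)(C)Oc12 | intermediate
11 | 6-bromo-8-(methoxymethoxy)-2,2-dimethyl-2H-chromene | COCOc1cc(Br)cc2C=CC(C)(C)Oc12 | intermediate
12 | methyl glycolate | COC(=O)CO | starting material
13 | methyl 2-(methoxymethoxy)acetate | COCOCC(=O)OC | intermediate
14 | N-methoxy-2-(methoxymethoxy)-N-methylacetamide | COCOCC(=O)N(C)OC | intermediate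
15 | [8-(methoxymethoxy)-2,2-dimethyl-2H-chromen-6-yl]lithium (formed in the flask, not isolated) | [Li]c1cc(OCOC)c2OC(C)(C)C=Cc2c1 | intermediate
16 | 2-(methoxymethoxy)-1-[8-(methoxymethoxy)-2,2-dimethyl-2H-chromen-6-yl]ethan-1-one | COCOCC(=O)c1cc(OCOC)c2OC(C)(C)C=Cc2c1 | intermediate
17 | carbon monoxide | [C-]#[O+] | starting material
18 | 2-(methoxymethoxy)-1-[8-(methoxymethoxy)-2,2-dimethyl-2H-chromen-6-yl]-3-[2,4,6-tris(methoxymethoxy)phenyl]propane-1,3-dione, as its chelated (E)-enol | COCOc1cc(OCOC)c(C(=O)/C(OCOC)=C(\O)c2cc(OCOC)c3c(c2)C=CC(C)(C)O3)c(OCOC)c1 | intermediate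
19 | 2-hydroxy-1-(8-hydroxy-2,2-dimethyl-2H-chromen-6-yl)-3-(2,4,6-trihydroxyphenyl)propane-1,3-dione (racemic, tautomerising, formed in the flask, not isolated) | Oc1cc(O)c(C(=O)C(O)C(=O)c2cc(O)c3OC(C)(C)C=Cc3c2)c(O)c1 | intermediate
20 | 3,5,7-trihydroxy-2-(8-hydroxy-2,2-dimethyl-2H-chromen-6-yl)-4H-chromen-4-one | Oc1cc(O)c2c(=O)c(O)c(-c3cc(O)c4OC(C)(C)C=Cc4c3)oc2c1 | intermediate
21 | 1-bromo-3-methylbut-2-ene (prenyl bromide) | CC(C)=CCBr | starting material
22 | 3,5-dihydroxy-2-(8-hydroxy-2,2-dimethyl-2H-chromen-6-yl)-7-[(3-methylbut-2-en-1-yl)oxy]-4H-chromen-4-one | CC(C)=CCOc1cc(O)c2c(=O)c(O)c(-c3cc(O)c4OC(C)(C)C=Cc4c3)oc2c1 | intermediate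
23 | 3,5-dihydroxy-2-(8-hydroxy-2,2-dimethyl-2H-chromen-6-yl)-8-(2-methylbut-3-en-2-yl)-4H-chromene-4,7(8H)-dione (racemic dienone, formed in the flask, not isolated) | C=CC(C)(C)C1C(=O)C=C(O)C2=C1OC(c3cc(O)c4OC(C)(C)C=Cc4c3)=C(O)C2=O | intermediate
24 | broussonol A, 3,5,7-trihydroxy-2-(8-hydroxy-2,2-dimethyl-2H-chromen-6-yl)-8-(2-methylbut-3-en-2-yl)-4H-chromen-4-one (no stereocentre) | C=CC(C)(C)c1c(O)cc(O)c2c(=O)c(O)c(-c3cc(O)c4c(c3)C=CC(C)(C)O4)oc12 | target

**Step count**

Total: 13 steps. Longest linear sequence: 9 steps (steps 3, 4, 5, 6, 9, 10, 11, 12, 13, from 4-bromo-2-methoxyphenol).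

**Steps most likely to fail, with fallbacks**

Step 10. The pairing of a di-ortho-oxygenated iodide with an α-alkoxy ketone enolate is untested. The crowded aryl palladium may take up CO or the tetrasubstituted enolate only slowly. Reduction of the iodide, arylation without CO, O-acylation to an enol ester, capture of the aroyl palladium by the silylamide, or self-condensation of the ketone could then take over. The fallback builds the same diketone by a classical crossed Claisen condensation with the polarity of the fragments exchanged, so that the C2–C3 bond (flavone numbering) is formed instead.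
- It sets out from 2, 11 and 14.
- Aryllithium 3 (from 2 as in step 2) is added to Weinreb amide 14 in THF at −78 °C to give 2-(methoxymethoxy)-1-[2,4,6-tris(methoxymethoxy)phenyl]ethan-1-one F1.
- Aryllithium 15 (from 11 as in step 9) is added to excess methyl chloroformate at −78 °C to give methyl 8-(methoxymethoxy)-2,2-dimethyl-2H-chromene-6-carboxylate F2.
- The lithium enolate of F1 (LiN(SiMe3)2, 2.2 equiv, THF, −78 °C → rt) is acylated by the unhindered ester F2; deprotonation of the product drives the condensation, and acetic acid work-up should return the route at 18.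

Step 12. Alkylation may not stop at the 7-oxygen: the 3-OH or the ring B phenol may react, or ring A may be C-prenylated. The fallback replaces selection by acidity with a protecting-group sequence.
- It sets out from 20.
- Peracetylation (Ac2O, pyridine) gives 2-[8-(acetyloxy)-2,2-dimethyl-2H-chromen-6-yl]-4-oxo-4H-chromene-3,5,7-triyl triacetate F3.
- The most labile 7-O-acetyl group is removed selectively (PhSH, imidazole, N-methylpyrrolidone, 0 °C) to give 2-[8-(acetyloxy)-2,2-dimethyl-2H-chromen-6-yl]-7-hydroxy-4-oxo-4H-chromene-3,5-diyl diacetate F4.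
- Mitsunobu etherification of this single free phenol (3-methylbut-2-en-1-ol, PPh3, diisopropyl azodicarboxylate, THF, 0 °C) gives 2-[8-(acetyloxy)-2,2-dimethyl-2H-chromen-6-yl]-7-[(3-methylbut-2-en-1-yl)oxy]-4-oxo-4H-chromene-3,5-diyl diacetate F5.
- Methanolysis (K2CO3, MeOH, rt) removes the three acetates and returns the route at 22.

Step 13. The allyl group may migrate to C6 instead of C8. It may also travel on from C8 to C6 by a Cope shift as a linear prenyl group, or the 7-OH may cyclise onto the new alkene. The fallback runs the rearrangement on an acetate-masked substrate and traps the new phenol as it forms.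
- It sets out from 22.
- Acetylation (Ac2O, pyridine) gives the same tri-O-acetyl prenyl ether, 2-[8-(acetyloxy)-2,2-dimethyl-2H-chromen-6-yl]-7-[(3-methylbut-2-en-1-yl)oxy]-4-oxo-4H-chromene-3,5-diyl diacetate F5. If the fallback for step 12 is in use, F5 is taken on directly.
- With the 5-oxygen acetylated the chelate to C4=O is absent and C6 is more crowded, which should direct the shift to C8.
- Heating F5 in PhNEt2 with Ac2O and NaOAc (about 190 °C) should give the rearranged, in situ acetylated 2-[8-(acetyloxy)-2,2-dimethyl-2H-chromen-6-yl]-8-(2-methylbut-3-en-2-yl)-4-oxo-4H-chromene-3,5,7-triyl triacetate F6. The acetylated phenol can neither cyclise nor rearrange further.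
- Methanolysis (K2CO3, MeOH, rt) returns the route at the target 24.

**Further compounds**

F1 | step 10 | 2-(methoxymethoxy)-1-[2,4,6-tris(methoxymethoxy)phenyl]ethan-1-one | COCOCC(=O)c1c(OCOC)cc(OCOC)cc1OCOC
F2 | step 10 | methyl 8-(methoxymethoxy)-2,2-dimethyl-2H-chromene-6-carboxylate | COCOc1cc(C(=O)OC)cc2C=CC(C)(C)Oc12
F3 | step 12 | 2-[8-(acetyloxy)-2,2-dimethyl-2H-chromen-6-yl]-4-oxo-4H-chromene-3,5,7-triyl triacetate | CC(=O)Oc1cc(OC(C)=O)c2c(=O)c(OC(C)=O)c(-c3cc(OC(C)=O)c4OC(C)(C)C=Cc4c3)oc2c1
F4 | step 12 | 2-[8-(acetyloxy)-2,2-dimethyl-2H-chromen-6-yl]-7-hydroxy-4-oxo-4H-chromene-3,5-diyl diacetate | Oc1cc(OC(C)=O)c2c(=O)c(OC(C)=O)c(-c3cc(OC(C)=O)c4OC(C)(C)C=Cc4c3)oc2c1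
F5 | step 12 | 2-[8-(acetyloxy)-2,2-dimethyl-2H-chromen-6-yl]-7-[(3-methylbut-2-en-1-yl)oxy]-4-oxo-4H-chromene-3,5-diyl diacetate | CC(C)=CCOc1cc(OC(C)=O)c2c(=O)c(OC(C)=O)c(-c3cc(OC(C)=O)c4OC(C)(C)C=Cc4c3)oc2c1
F6 | step 13 | 2-[8-(acetyloxy)-2,2-dimethyl-2H-chromen-6-yl]-8-(2-methylbut-3-en-2-yl)-4-oxo-4H-chromene-3,5,7-triyl triacetate | C=CC(C)(C)c1c(OC(C)=O)cc(OC(C)=O)c2c(=O)c(OC(C)=O)c(-c3cc(OC(C)=O)c4OC(C)(C)C=Cc4c3)oc12
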